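## Retrosynthetic overview

1. The route rests on one feature: C5–C10 (labdane numbering) is the only bond common to rings A and B, so cutting it opens the trans-decalin to a single ten-membered carbocycle C1–C10. In that ring C10 carries an exocyclic methylene (the later C20 methyl) and C5 is the β-carbon of an E-enone C5=C6–C7=O.
2. A transannular radical addition started by hydrogen-atom transfer forms that bond, closes rings A and B in one event and sets C5 and C10. The 7-ketone then gives the axial 7α-acetate, and C15 is unmasked and oxidized last.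
3. The ten-membered ring is made before rings A and B, by a Nozaki–Hiyama–Kishi closure of C7–C8 (C8 iodoalkene onto C7 enal) and oxidation.
4. C9, the only ring stereocentre of the macrocycle, comes from a copper-catalysed SN2′ alkynylation of an allylic phosphate. The alkyne is the precursor of the C8 iodoalkene.
5. The phosphate is assembled by two Horner–Wadsworth–Emmons reactions from (S)-citronellol (C9, C11–C16), triethyl phosphonoacetate (C10/C20 and C6/C7) and isobutyronitrile with 1-bromo-3-chloropropane (C1–C5, C18, C19).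

Key step: step 16

Remarks before the steps:
- Labdane numbering is used for all intermediates; α/β refer to the usual drawing with the C20 methyl β.
- C15 is carried as a tert-butyldiphenylsilyl ether and not as an ester, because steps 6 and 12 use i-Bu2AlH; the acid is made in the last step.
- Assumption: in step 9 the ligand antipode is the one that adds the alkynyl group to the Re face of C9. Both antipodes are accessible, and the sense of induction is read in a trial run from the diastereomer ratio against the fixed C13 centre.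

## Route

Step 1
Reactants: 1 (S)-citronellol
Product: 2 (S)-tert-butyl[(3,7-dimethyloct-6-en-1-yl)oxy]diphenylsilane
Conditions: TBDPSCl, imidazole, DMF, rt
Reagents that add atoms: tert-butyl(chloro)diphenylsilane, CC(C)(C)[Si](Cl)(c1ccccc1)c1ccccc1
Why: Imidazole-promoted silylation masks the future C15 as a primary silyl ether that should survive the hydride, organometallic and radical steps and is removed by fluoride at the end; the C13 centre comes unchanged from the chiral pool.

Step 2
Reactants: 2 (S)-tert-butyl[(3,7-dimethyloct-6-en-1-yl)oxy]diphenylsilane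
Product: 4 (4S)-6-[(tert-butyldiphenylsilyl)oxy]-4-methylhexanal, via ozonide 3 (not isolated)
Conditions: O3, CH2Cl2, −78 °C; then PPh3, −78 °C → rt
Reagents that add atoms: ozone, [O-][O+]=O
Why: Ozonolysis with reductive work-up cleaves the only alkene and turns the alkene CH into the aldehyde carbon that becomes C9.

Step 3
Reactants: 5 isobutyronitrile; 6 1-bromo-3-chloropropane
Product: 7 5-chloro-2,2-dimethylpentanenitrile
Conditions: LiN(i-Pr)2, THF, −78 °C; then 6, −78 °C → rt
Reagents that add atoms: none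
Why: α-Alkylation of the lithiated nitrile takes place at the bromide end of the dihalide (better leaving group) and builds the quaternary C4 with the C1–C3 chain and C5 as the nitrile.

Step 4
Reactants: 7 5-chloro-2,2-dimethylpentanenitrile; 8 triethyl phosphonoacetate
Product: 9 ethyl 6-cyano-2-(diethoxyphosphoryl)-6-methylheptanoate (racemic at C2)
Conditions: NaH, DMF, 0 °C; then 7, NaI (cat.), 70 °C
Reagents that add atoms: none
Why: C-Alkylation of the sodium phosphonoacetate by the primary chloride (Finkelstein exchange in the flask) joins C1 to the future C10 and gives the substituted Horner–Wadsworth–Emmons reagent; an excess of 8 limits dialkylation.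

Step 5
Reactants: 4 (4S)-6-[(tert-butyldiphenylsilyl)oxy]-4-methylhexanal; 9 ethyl 6-cyano-2-(diethoxyphosphoryl)-6-methylheptanoate
Product: 10 ethyl (2E,6S)-8-[(tert-butyldiphenylsilyl)oxy]-2-(4-cyano-4-methylpentyl)-6-methyloct-2-enoate
Conditions: NaH, THF, 0 °C; then 4, 0 °C → rt; E isomer purified on silica
Reagents that add atoms: none
Why: Horner–Wadsworth–Emmons olefination forms C9=C10 and should give mainly the isomer with the ester (C20) trans to the side chain; the minor Z ester is removed because the alkene geometry fixes the sense of induction in step 9.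

Step 6
Reactants: 10 ethyl (2E,6S)-8-[(tert-butyldiphenylsilyl)oxy]-2-(4-cyano-4-methylpentyl)-6-methyloct-2-enoate
Product: 12 (6E,10S)-12-[(tert-butyldiphenylsilyl)oxy]-6-(hydroxymethyl)-2,2,10-trimethyldodec-6-enal, via aluminated aldimine 11 (not isolated)
Conditions: i-Bu2AlH (4.5 equiv), CH2Cl2, −78 → 0 °C; then aq. Rochelle salt, aq. citric acid
Reagents that add atoms: water, O
Why: i-Bu2AlH reduces the conjugated ester 1,2 to the C20 allylic alcohol and the tertiary nitrile to the N-aluminated aldimine, which hydrolyses on work-up to the non-enolizable neopentyl aldehyde C5.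

Step 7
Reactants: 12 (6E,10S)-12-[(tert-butyldiphenylsilyl)oxy]-6-(hydroxymethyl)-2,2,10-trimethyldodec-6-enal; 8 triethyl phosphonoacetate
Product: 13 ethyl (2E,8E,12S)-14-[(tert-butyldiphenylsilyl)oxy]-8-(hydroxymethyl)-4,4,12-trimethyltetradeca-2,8-dienoate
Conditions: 8, NaH, THF, 0 °C (anion preformed); then 12, 0 °C → rt
Reagents that add atoms: none
Why: Horner–Wadsworth–Emmons olefination of the hindered, non-enolizable aldehyde should give the E-enoate C5=C6–C7, the future enone arm; the free allylic alcohol is tolerated because no excess base is present.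

Step 8
Reactants: 13 ethyl (2E,8E,12S)-14-[(tert-butyldiphenylsilyl)oxy]-8-(hydroxymethyl)-4,4,12-trimethyltetradeca-2,8-dienoate
Product: 14 ethyl (2E,8E,12S)-14-[(tert-butyldiphenylsilyl)oxy]-8-{[(diethoxyphosphoryl)oxy]methyl}-4,4,12-trimethyltetradeca-2,8-dienoate
Conditions: ClP(O)(OEt)2, Et3N, DMAP (cat.), CH2Cl2, 0 °C
Reagents that add atoms: diethyl chlorophosphate, CCOP(=O)(Cl)OCC
Why: Phosphorylation of the primary allylic alcohol puts at C20 the leaving group needed for copper-catalysed allylic substitution.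

Step 9
Reactants: 14 ethyl (2E,8E,12S)-14-[(tert-butyldiphenylsilyl)oxy]-8-{[(diethoxyphosphoryl)oxy]methyl}-4,4,12-trimethyltetradeca-2,8-dienoate; 15 trimethylsilylacetylene
Product: 17 ethyl (2E,9R,12S)-14-[(tert-butyldiphenylsilyl)oxy]-4,4,12-trimethyl-8-methylidene-9-[(trimethylsilyl)ethynyl]tetradec-2-enoate, via alkynylalane 16 (not isolated)
Conditions: 15, i-Bu2AlH, Et3N (5 mol %), hexane, rt; then 14, CuCl2·2H2O (5 mol %), chiral 4,5-diphenylimidazolinium salt with an N-(2-sulfonatoaryl) group (carbene precursor, 5 mol %), THF, −30 °C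
Reagents that add atoms: none
Why: Copper-catalysed enantioselective allylic substitution (SN2′) with an alkynylaluminium: the carbene–copper alkynyl adds at C9 anti to the leaving phosphate while C10=C20 becomes the methylene group, and the ligand antipode that attacks the Re face of C9 of the E-alkene sets 9R under catalyst control (C13 is too remote to interfere).

Step 10
Reactants: 17 ethyl (2E,9R,12S)-14-[(tert-butyldiphenylsilyl)oxy]-4,4,12-trimethyl-8-methylidene-9-[(trimethylsilyl)ethynyl]tetradec-2-enoate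
Product: 18 ethyl (2E,9R,12S)-14-[(tert-butyldiphenylsilyl)oxy]-9-ethynyl-4,4,12-trimethyl-8-methylidenetetradec-2-enoate
Conditions: K2CO3 (cat.), EtOH, rt
Reagents that add atoms: none
Why: Base-catalysed ethanolysis cleaves the alkynyl C–Si bond; ethanol matches the ethyl ester, and the mild base should leave the doubly activated C9–H alone.

Step 11
Reactants: 18 ethyl (2E,9R,12S)-14-[(tert-butyldiphenylsilyl)oxy]-9-ethynyl-4,4,12-trimethyl-8-methylidenetetradec-2-enoate
Product: 20 ethyl (2E,9R,12S)-14-[(tert-butyldiphenylsilyl)oxy]-9-(1-iodoethenyl)-4,4,12-trimethyl-8-methylidenetetradec-2-enoate, via alkenylborane 19 (not isolated)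
Conditions: B-iodo-9-BBN, pentane/CH2Cl2, −20 °C; then AcOH, 0 °C
Reagents that add atoms: B-iodo-9-borabicyclo[3.3.1]nonane, IB1C2CCCC1CCC2
Why: Syn iodoboration of the terminal alkyne places boron on C17 and iodine on C8 (Markovnikov haloboration), and protodeboronation with acetic acid leaves the 2-iodo-1-alkene; alkenes, ester and silyl ether should not react at this temperature.

Step 12
Reactants: 20 ethyl (2E,9R,12S)-14-[(tert-butyldiphenylsilyl)oxy]-9-(1-iodoethenyl)-4,4,12-trimethyl-8-methylidenetetradec-2-enoate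
Product: 21 (2E,9R,12S)-14-[(tert-butyldiphenylsilyl)oxy]-9-(1-iodoethenyl)-4,4,12-trimethyl-8-methylidenetetradec-2-en-1-ol
Conditions: i-Bu2AlH (2.5 equiv), CH2Cl2, −78 °C
Reagents that add atoms: none
Why: 1,2-Reduction of the enoate gives the E-allylic alcohol at C7; iodoalkene and silyl ether are inert to the hydride at −78 °C.

Step 13
Reactants: 21 (2E,9R,12S)-14-[(tert-butyldiphenylsilyl)oxy]-9-(1-iodoethenyl)-4,4,12-trimethyl-8-methylidenetetradec-2-en-1-ol
Product: 22 (2E,9R,12S)-14-[(tert-butyldiphenylsilyl)oxy]-9-(1-iodoethenyl)-4,4,12-trimethyl-8-methylidenetetradec-2-enal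
Conditions: MnO2, CH2Cl2, rt
Reagents that add atoms: none
Why: Allylic oxidation with MnO2 gives the E-enal under neutral conditions that leave the doubly allylic C9–H untouched.

Step 14
Reactants: 22 (2E,9R,12S)-14-[(tert-butyldiphenylsilyl)oxy]-9-(1-iodoethenyl)-4,4,12-trimethyl-8-methylidenetetradec-2-enal
Product: 23 (2E,9R)-9-{(3S)-5-[(tert-butyldiphenylsilyl)oxy]-3-methylpentyl}-4,4-dimethyl-8,10-dimethylidenecyclodec-2-en-1-ol (both C1 epimers)
Conditions: CrCl2 (8 equiv), NiCl2 (cat.), degassed DMSO/THF, rt, slow addition to 2 mM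
Reagents that add atoms: none
Why: Nozaki–Hiyama–Kishi reaction: zerovalent nickel (from NiCl2 and CrCl2) inserts into the C8–I bond, transmetalation gives an alkenyl species of trivalent chromium that adds 1,2 to the C7 enal under neutral conditions and high dilution, which closes the ten-membered ring with the E alkene already in place; the C7 configuration does not matter because C7 is oxidized next.

Step 15
Reactants: 23 (2E,9R)-9-{(3S)-5-[(tert-butyldiphenylsilyl)oxy]-3-methylpentyl}-4,4-dimethyl-8,10-dimethylidenecyclodec-2-en-1-ol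
Product: 24 (2E,9R)-9-{(3S)-5-[(tert-butyldiphenylsilyl)oxy]-3-methylpentyl}-4,4-dimethyl-8,10-dimethylidenecyclodec-2-en-1-one
Conditions: DMP, pyridine, CH2Cl2, 0 °C; used at once
Reagents that add atoms: none
Why: Dess–Martin oxidation of the doubly allylic alcohol gives the cross-conjugated dienone under buffered conditions that should not epimerize or isomerize the γ-stereocentre C9.

Step 16
Reactants: 24 (2E,9R)-9-{(3S)-5-[(tert-butyldiphenylsilyl)oxy]-3-methylpentyl}-4,4-dimethyl-8,10-dimethylidenecyclodec-2-en-1-one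
Product: 25 (13S)-15-[(tert-butyldiphenylsilyl)oxy]labd-8(17)-en-7-one (5S,9R,10S)
Conditions: Fe(acac)3 (30 mol %), PhSiH3 (2 equiv), EtOH/(CH2OH)2 5:1, 60 °C, 5 mM
Reagents that add atoms: none
Why: Proposed new method: Fe(acac)3 and PhSiH3 in ethanol form a hydride of trivalent iron that transfers a hydrogen atom to C20 of the electron-rich 1,1-dialkyl alkene, the tertiary C10 radical adds across the ring to C5 (the β-carbon of the E-enone), and the C6 α-keto radical is reduced by divalent iron to the enolate and protonated by ethanol; the closest known reactions are the Fe(acac)3/PhSiH3 reductive coupling of 1,1-disubstituted alkenes with enones (a Giese addition started by hydrogen-atom transfer) and the transannular closure of cyclodeca-1,5-dienes to trans-decalins. Ring A (C10, C1–C5) closes in the 6-exo mode and ring B (C10, C9–C5) in the 6-endo mode, because C6 lies outside ring A and inside ring B. C10 is controlled by C9, the only ring stereocentre: in the chair–chair-like folding the C9 side chain sits pseudo-equatorially, so the C10 radical, planar until the bond forms, bonds through the face that leaves the new methyl C20 axial and anti to H9. C5 is controlled by the E geometry of C5=C6, which holds C4 and C7 trans and lets C10 reach only the face of C5 on which H5 ends up anti to C20 (trans fusion). The step needs hydrogen-atom transfer to C10=C20 in preference to the two enone alkenes, and C5 in preference to every other acceptor carbon: the first rests on the higher reactivity of the electron-rich alkene towards the metal hydride, the second on C5 being the only enone β-carbon within six-membered reach (attack on C17 would need a four-membered ring), and high dilution suppresses intermolecular addition to C17.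

Step 17
Reactants: 25 (13S)-15-[(tert-butyldiphenylsilyl)oxy]labd-8(17)-en-7-one
Product: 26 (13S)-15-[(tert-butyldiphenylsilyl)oxy]labd-8(17)-en-7α-ol (5S,7R,9R,10S)
Conditions: (S)-2-methyl-CBS-oxazaborolidine (0.5 equiv), catecholborane, toluene, −78 °C
Reagents that add atoms: none
Why: Corey–Bakshi–Shibata reduction: with the (S)-oxazaborolidine the ketone binds with the C8 alkene arm as the large group and hydride is delivered 1,2 to the β (equatorial) face of C7, which gives the axial 7α (7R) alcohol; a bulky hydride donor prefers the same equatorial approach, so catalyst and substrate should be matched.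

Step 18
Reactants: 26 (13S)-15-[(tert-butyldiphenylsilyl)oxy]labd-8(17)-en-7α-ol
Product: 27 (13S)-15-[(tert-butyldiphenylsilyl)oxy]labd-8(17)-en-7α-yl acetate
Conditions: Ac2O, pyridine, DMAP (cat.), rt
Reagents that add atoms: acetic anhydride, CC(=O)OC(C)=O
Why: DMAP-catalysed acylation of the axial allylic alcohol takes place at oxygen with retention at C7.

Step 19
Reactants: 27 (13S)-15-[(tert-butyldiphenylsilyl)oxy]labd-8(17)-en-7α-yl acetate
Product: 28 (13S)-15-hydroxylabd-8(17)-en-7α-yl acetate
Conditions: Bu4NF, AcOH (1:1), THF, rt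
Reagents that add atoms: none
Why: Fluoride cleaves the Si–O bond of the primary silyl ether, and buffering with acetic acid should keep the allylic acetate from hydrolysis.

Step 20
Reactants: 28 (13S)-15-hydroxylabd-8(17)-en-7α-yl acetate
Product: 30 (5S,7R,9R,10S,13S)-7-acetoxylabd-8(17)-en-15-oic acid, via aldehyde 29 (not isolated)
Conditions: TEMPO (20 mol %), PhI(OAc)2 (2.5 equiv), MeCN/H2O 1:1, rt
Reagents that add atoms: water, O
Why: Oxoammonium (TEMPO) oxidation takes the primary alcohol to the aldehyde, whose hydrate is oxidized on to the acid in the aqueous medium; the allylic acetate and the 1,1-disubstituted alkene should be inert.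

## Compound list

1 | (S)-citronellol | CC(C)=CCC[C@H](C)CCO | starting material
2 | (S)-tert-butyl[(3,7-dimethyloct-6-en-1-yl)oxy]diphenylsilane | CC(C)=CCC[C@H](C)CCO[Si](c1ccccc1)(c1ccccc1)C(C)(C)C | intermediate
3 | ozonide of 2 (3,3-dimethyl-1,2,4-trioxolane carrying the silyloxy chain at C5) | CC1(C)OOC(CC[C@H](C)CCO[Si](c2ccccc2)(c2ccccc2)C(C)(C)C)O1 | intermediate (not isolated)
4 | (4S)-6-[(tert-butyldiphenylsilyl)oxy]-4-methylhexanal | O=CCC[C@H](C)CCO[Si](c1ccccc1)(c1ccccc1)C(C)(C)C | intermediate
5 | isobutyronitrile | CC(C)C#N | starting material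
6 | 1-bromo-3-chloropropane | ClCCCBr | starting material
7 | 5-chloro-2,2-dimethylpentanenitrile | CC(C)(CCCCl)C#N | intermediate
8 | triethyl phosphonoacetate | CCOC(=O)CP(=O)(OCC)OCC | starting material
9 | ethyl 6-cyano-2-(diethoxyphosphoryl)-6-methylheptanoate | CCOC(=O)C(CCCC(C)(C)C#N)P(=O)(OCC)OCC | intermediate
10 | ethyl (2E,6S)-8-[(tert-butyldiphenylsilyl)oxy]-2-(4-cyano-4-methylpentyl)-6-methyloct-2-enoate | CCOC(=O)/C(CCCC(C)(C)C#N)=C/CC[C@H](C)CCO[Si](c1ccccc1)(c1ccccc1)C(C)(C)C | intermediate
11 | diisobutylaluminium alkoxide and N-(diisobutylaluminio)aldimine from 10 | CC(C)C[Al](CC(C)C)OC/C(CCCC(C)(C)C=N[Al](CC(C)C)CC(C)C)=C/CC[C@H](C)CCO[Si](c1ccccc1)(c1ccccc1)C(C)(C)C | intermediate (not isolated)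
12 | (6E,10S)-12-[(tert-butyldiphenylsilyl)oxy]-6-(hydroxymethyl)-2,2,10-trimethyldodec-6-enal | O=CC(C)(C)CCC/C(CO)=C\CC[C@H](C)CCO[Si](c1ccccc1)(c1ccccc1)C(C)(C)C | intermediate
13 | ethyl (2E,8E,12S)-14-[(tert-butyldiphenylsilyl)oxy]-8-(hydroxymethyl)-4,4,12-trimethyltetradeca-2,8-dienoate | CCOC(=O)/C=C/C(C)(C)CCC/C(CO)=C\CC[C@H](C)CCO[Si](c1ccccc1)(c1ccccc1)C(C)(C)C | intermediate
14 | diethyl phosphate of 13 (phosphate on the C8 hydroxymethyl group) | CCOC(=O)/C=C/C(C)(C)CCC/C(COP(=O)(OCC)OCC)=C\CC[C@H](C)CCO[Si](c1ccccc1)(c1ccccc1)C(C)(C)C | intermediate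
15 | trimethylsilylacetylene | C#C[Si](C)(C)C | starting material
16 | diisobutyl[(trimethylsilyl)ethynyl]aluminium | CC(C)C[Al](CC(C)C)C#C[Si](C)(C)C | intermediate (not isolated)
17 | ethyl (2E,9R,12S)-14-[(tert-butyldiphenylsilyl)oxy]-4,4,12-trimethyl-8-methylidene-9-[(trimethylsilyl)ethynyl]tetradec-2-enoate | CCOC(=O)/C=C/C(C)(C)CCCC(=C)[C@H](C#C[Si](C)(C)C)CC[C@H](C)CCO[Si](c1ccccc1)(c1ccccc1)C(C)(C)C | intermediate
18 | ethyl (2E,9R,12S)-14-[(tert-butyldiphenylsilyl)oxy]-9-ethynyl-4,4,12-trimethyl-8-methylidenetetradec-2-enoate | CCOC(=O)/C=C/C(C)(C)CCCC(=C)[C@H](C#C)CC[C@H](C)CCO[Si](c1ccccc1)(c1ccccc1)C(C)(C)C | intermediate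
19 | (Z)-2-iodoalkenyl-9-BBN adduct of 18 (boron on C17, iodine on C8, cis) | CCOC(=O)/C=C/C(C)(C)CCCC(=C)[C@H](/C(I)=C/B1C2CCCC1CCC2)CC[C@H](C)CCO[Si](c3ccccc3)(c3ccccc3)C(C)(C)C | intermediate (not isolated)
20 | ethyl (2E,9R,12S)-14-[(tert-butyldiphenylsilyl)oxy]-9-(1-iodoethenyl)-4,4,12-trimethyl-8-methylidenetetradec-2-enoate | CCOC(=O)/C=C/C(C)(C)CCCC(=C)[C@H](C(I)=C)CC[C@H](C)CCO[Si](c1ccccc1)(c1ccccc1)C(C)(C)C | intermediate
21 | (2E,9R,12S)-14-[(tert-butyldiphenylsilyl)oxy]-9-(1-iodoethenyl)-4,4,12-trimethyl-8-methylidenetetradec-2-en-1-ol | OC/C=C/C(C)(C)CCCC(=C)[C@H](C(I)=C)CC[C@H](C)CCO[Si](c1ccccc1)(c1ccccc1)C(C)(C)C | intermediate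
22 | (2E,9R,12S)-14-[(tert-butyldiphenylsilyl)oxy]-9-(1-iodoethenyl)-4,4,12-trimethyl-8-methylidenetetradec-2-enal | O=C/C=C/C(C)(C)CCCC(=C)[C@H](C(I)=C)CC[C@H](C)CCO[Si](c1ccccc1)(c1ccccc1)C(C)(C)C | intermediate
23 | (2E,9R)-9-{(3S)-5-[(tert-butyldiphenylsilyl)oxy]-3-methylpentyl}-4,4-dimethyl-8,10-dimethylidenecyclodec-2-en-1-ol (both C1 epimers) | C=C1CCCC(C)(C)/C=C/C(O)C(=C)[C@@H]1CC[C@H](C)CCO[Si](c2ccccc2)(c2ccccc2)C(C)(C)C | intermediate
24 | (2E,9R)-9-{(3S)-5-[(tert-butyldiphenylsilyl)oxy]-3-methylpentyl}-4,4-dimethyl-8,10-dimethylidenecyclodec-2-en-1-one (key-step precursor) | C=C1CCCC(C)(C)/C=C/C(=O)C(=C)[C@@H]1CC[C@H](C)CCO[Si](c2ccccc2)(c2ccccc2)C(C)(C)C | intermediate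
25 | (5S,9R,10S,13S)-15-[(tert-butyldiphenylsilyl)oxy]labd-8(17)-en-7-one (key-step product) | C=C1C(=O)C[C@H]2C(C)(C)CCC[C@]2(C)[C@H]1CC[C@H](C)CCO[Si](c3ccccc3)(c3ccccc3)C(C)(C)C | intermediate
26 | (5S,7R,9R,10S,13S)-15-[(tert-butyldiphenylsilyl)oxy]labd-8(17)-en-7α-ol | C=C1[C@H](O)C[C@H]2C(C)(C)CCC[C@]2(C)[C@H]1CC[C@H](C)CCO[Si](c3ccccc3)(c3ccccc3)C(C)(C)C | intermediate
27 | (5S,7R,9R,10S,13S)-15-[(tert-butyldiphenylsilyl)oxy]labd-8(17)-en-7α-yl acetate | C=C1[C@H](OC(C)=O)C[C@H]2C(C)(C)CCC[C@]2(C)[C@H]1CC[C@H](C)CCO[Si](c3ccccc3)(c3ccccc3)C(C)(C)C | intermediate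
28 | (5S,7R,9R,10S,13S)-15-hydroxylabd-8(17)-en-7α-yl acetate | C=C1[C@H](OC(C)=O)C[C@H]2C(C)(C)CCC[C@]2(C)[C@H]1CC[C@H](C)CCO | intermediate
29 | (5S,7R,9R,10S,13S)-7α-acetoxylabd-8(17)-en-15-al | C=C1[C@H](OC(C)=O)C[C@H]2C(C)(C)CCC[C@]2(C)[C@H]1CC[C@H](C)CC=O | intermediate (not isolated)
30 | (5S,7R,9R,10S,13S)-7α-acetoxylabd-8(17)-en-15-oic acid | C=C1[C@H](OC(C)=O)C[C@H]2C(C)(C)CCC[C@]2(C)[C@H]1CC[C@H](C)CC(=O)O | target

## Step count and risks

Total: 20 steps. Longest linear sequence: 18 steps (steps 1, 2, 5–20; the branch through steps 3 and 4 is equally long).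

Steps most likely to fail:

1. Step 16 (proposed new method). The hydrogen atom may go to the enone methylene C17 instead of C20, which would reduce the 8(17) alkene of substrate or product. The C10 radical may add to C17 of a second molecule. The ring may also fold with the C9 chain axial and give the wrong C5/C10 pair. The fallback uses known reactions and closes rings A and B one after the other instead of across a macrocycle; it sets out from 17. Fe(acac)3 and PhSiH3 in EtOH/ethylene glycol on 17 should bring about a 6-exo Giese cyclization started by hydrogen-atom transfer onto the enoate, a known intramolecular reaction, which forms C5–C10 and gives the ring A ester F1. K2CO3 in EtOH then gives the terminal alkyne F2. B-iodo-9-BBN followed by AcOH gives the iodoalkene F3. i-Bu2AlH at −78 °C gives the aldehyde F4. A six-membered Nozaki–Hiyama–Kishi closure (CrCl2, NiCl2 cat., DMSO) forms C7–C8 and gives 26 together with its 7β-epimer F5. Dess–Martin oxidation of the mixture gives 25, where the fallback rejoins the route before step 17. The stereochemical question then lies in the 6-exo closure (C5 and C10 against C9) and would have to be checked there.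

2. Step 9. The allyl phosphate carries a substituent on its central carbon (C10), which may slow the copper step, lower the facial selectivity at C9 or let direct substitution at C20 compete. The fallback sets the same centre by reagent control and sets out from 13. Sharpless epoxidation (Ti(OiPr)4, L-(+)-diethyl tartrate, t-BuOOH, 4 Å sieves, CH2Cl2, −20 °C) should give the (8S,9S)-epoxy alcohol F6. Opening at C9 with inversion by diethyl[(trimethylsilyl)ethynyl]aluminium (from 15, n-BuLi and Et2AlCl; toluene, 0 °C) gives the diol F7 with the required C9 configuration. 1,1′-Thiocarbonyldiimidazole gives the cyclic thiocarbonate F8. Corey–Winter olefination with 1,3-dimethyl-2-phenyl-1,3,2-diazaphospholidine at 40 °C forms the C10=C20 methylene and comes back to the route at 17.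

3. Step 14. Oligomerization may outrun closure of the strained ten-membered ring, or the C8–I bond may be reduced without C–C bond formation. The fallback closes the same C7–C8 bond by an intramolecular acyl Stille coupling and sets out from 20. Me3SnSnMe3 with Pd(PPh3)4 gives the alkenylstannane F9. LiOH in THF/H2O gives the acid F10. 1-Chloro-N,N,2-trimethylprop-1-en-1-amine gives the acid chloride F11, which is used directly. Pd2(dba)3 with tri(2-furyl)phosphine in toluene at high dilution should give the dienone 24 directly, so the fallback rejoins the route at 24 and replaces steps 12–15.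

## Further compounds

F1 | step 16 | ring A ester: ethyl (2,6,6-trimethylcyclohexyl)acetate carrying on C10 the C9 arm of 17, with C5, C9 and C10 as in 25 (7,8-seco-labdane) | CCOC(=O)C[C@H]1C(C)(C)CCC[C@]1(C)[C@H](C#C[Si](C)(C)C)CC[C@H](C)CCO[Si](c2ccccc2)(c2ccccc2)C(C)(C)C
F2 | step 16 | terminal alkyne from F1 | CCOC(=O)C[C@H]1C(C)(C)CCC[C@]1(C)[C@H](C#C)CC[C@H](C)CCO[Si](c2ccccc2)(c2ccccc2)C(C)(C)C
F3 | step 16 | C8 iodoalkene ester from F2 | CCOC(=O)C[C@H]1C(C)(C)CCC[C@]1(C)[C@H](C(I)=C)CC[C@H](C)CCO[Si](c2ccccc2)(c2ccccc2)C(C)(C)C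
F4 | step 16 | C7 aldehyde from F3 | O=CC[C@H]1C(C)(C)CCC[C@]1(C)[C@H](C(I)=C)CC[C@H](C)CCO[Si](c2ccccc2)(c2ccccc2)C(C)(C)C
F5 | step 16 | (13S)-15-[(tert-butyldiphenylsilyl)oxy]labd-8(17)-en-7β-ol (7-epimer of 26) | C=C1[C@@H](O)C[C@H]2C(C)(C)CCC[C@]2(C)[C@H]1CC[C@H](C)CCO[Si](c3ccccc3)(c3ccccc3)C(C)(C)C
F6 | step 9 | ethyl (2E,8S,9S,12S)-14-[(tert-butyldiphenylsilyl)oxy]-8,9-epoxy-8-(hydroxymethyl)-4,4,12-trimethyltetradec-2-enoate | CCOC(=O)/C=C/C(C)(C)CCC[C@@]1(CO)O[C@H]1CC[C@H](C)CCO[Si](c2ccccc2)(c2ccccc2)C(C)(C)C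
F7 | step 9 | ethyl (2E,8R,9S,12S)-14-[(tert-butyldiphenylsilyl)oxy]-8-hydroxy-8-(hydroxymethyl)-4,4,12-trimethyl-9-[(trimethylsilyl)ethynyl]tetradec-2-enoate | CCOC(=O)/C=C/C(C)(C)CCC[C@](O)(CO)[C@H](C#C[Si](C)(C)C)CC[C@H](C)CCO[Si](c1ccccc1)(c1ccccc1)C(C)(C)C
F8 | step 9 | cyclic thiocarbonate (2-thioxo-1,3-dioxolane) of the diol F7 | CCOC(=O)/C=C/C(C)(C)CCC[C@]1(COC(=S)O1)[C@H](C#C[Si](C)(C)C)CC[C@H](C)CCO[Si](c2ccccc2)(c2ccccc2)C(C)(C)C
F9 | step 14 | ethyl (2E,9R,12S)-14-[(tert-butyldiphenylsilyl)oxy]-4,4,12-trimethyl-8-methylidene-9-[1-(trimethylstannyl)ethenyl]tetradec-2-enoate | CCOC(=O)/C=C/C(C)(C)CCCC(=C)[C@H](C(=C)[Sn](C)(C)C)CC[C@H](C)CCO[Si](c1ccccc1)(c1ccccc1)C(C)(C)C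
F10 | step 14 | carboxylic acid from F9 | OC(=O)/C=C/C(C)(C)CCCC(=C)[C@H](C(=C)[Sn](C)(C)C)CC[C@H](C)CCO[Si](c1ccccc1)(c1ccccc1)C(C)(C)C
F11 | step 14 | acid chloride from F10 | ClC(=O)/C=C/C(C)(C)CCCC(=C)[C@H](C(=C)[Sn](C)(C)C)CC[C@H](C)CCO[Si](c1ccccc1)(c1ccccc1)C(C)(C)C
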